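Take the constants as one ratio. Let S be the starting complex, A the complex with one exchanged, X the free incoming ligand, k_x the forward constant of S + X → A + leaving ligand, and k_s that of S + A → side product.

the same everywhere: starting complex 0.35 M; protic impurity 0.105 M
- zeta: incoming ligand 0.37 M; run made earlier
- delta: incoming ligand 0.81 M; run made earlier
- south: incoming ligand 0.525 M; time 3.0 h
- south-west: incoming ligand 0.875 M; time 3.0 h
- east: incoming ligand 1.05 M; time 3.0 h

| run | time / min | complex with one exchanged / % | complex with two exchanged / % | starting complex / % |
|---|---|---|---|---|
| zeta | 8.00 | 2.7 | 0.3 | 95.6 |
| zeta | 12.0 | 4.8 | 0.6 | 93.8 |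
| zeta | 20.0 | 5.9 | 0.2 | 91.0 |
| zeta | 30.0 | 7.4 | 0 | 86.4 |
| zeta | 50.0 | 10.1 | 0 | 78.3 |
| zeta | 90.0 | 11.1 | 0.1 | 65.7 |
| delta | 15.0 | 11.5 | 0.1 | 84.9 |
| delta | 30.0 | 17.3 | 0.5 | 71.7 |
| delta | 50.0 | 20.7 | 1.0 | 57.3 |
| delta | 60.0 | 22.2 | 1.4 | 52.2 |
| delta | 80.0 | 23.0 | 0.7 | 42.6 |
| delta | 90.0 | 22.4 | 1.7 | 38.4 |

(readings scatter by 0.5 percentage points)

- which of these holds the largest part of the starting complex at the end of south (complex with three exchanged / complex with two exchanged / starting complex / complex with one exchanged)
- which of these holds the largest part of the starting complex at the end of south-west (complex with three exchanged / complex with two exchanged / starting complex / complex with one exchanged)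
- which of these holds the largest part of the starting complex at the end of east (complex with three exchanged / complex with two exchanged / starting complex / complex with one exchanged)
- final complex with one exchanged in south, as a percentage of the starting complex charged

- percent here means starting complex units held: one side product counts as two
- steps that have been proposed: starting complex + complex with one exchanged -> side product; complex with one exchanged + incoming ligand <-> leaving ligand + complex with two exchanged; starting complex + incoming ligand <-> leaving ligand + complex with one exchanged; protic impurity + incoming ligand -> quenched reagent; complex with two exchanged + incoming ligand <-> leaving ligand + complex with three exchanged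

First follow one A molecule. In delta at 90.0 min, the readings put nearly all of the A lost in side product, not in complex with two exchanged, so drop that branch.

Then ask how much A can stand. Leaving the way back aside, A is made at k_x·S·X and lost at k_s·S·A. S stands in both, so it cancels, and A tends toward a quasi-steady level near (k_x/k_s)·X.

Take X as the charge less the impurity less the ligand taken up by S. Where A flattens, A/X reads 0.209 in zeta at 90.0 min and 0.143 in delta at 80.0 min. Their mean, 0.176, is ρ, the standstill ratio: molar A held per molar free ligand. It is a rough reading, with zeta above delta.

In south, suppose exchange takes up half the S charge, which leaves X = 0.245 M at the end. I therefore expect A near 12.3%.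

Does S stay above that? Once A stands at ρX, the fractional loss of S scales with X, so scale delta's S reading by time and by the ligand charge less the impurity. By this estimate south keeps 32.0% of S, more than A. South-west should keep 12.4% against A at 29.9%, so expect A to lead. East should keep 7.69% against 38.7%, so expect A to lead there too.

The forecast names starting complex, complex with one exchanged and complex with one exchanged for south, south-west and east, with 16% of A in south (range 12% to 20%), higher than my 12.3%, and says “so starting complex stays largest”.

The flask gives starting complex, complex with one exchanged and complex with one exchanged, with 14.1% of A in south.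

    starting complex + complex with one exchanged → side product (k = 9.60 × 10⁻⁴ M⁻¹ s⁻¹)
    complex with one exchanged + incoming ligand ⇌ leaving ligand + complex with two exchanged (K = 2.20, k = 1.90 × 10⁻⁵ M⁻¹ s⁻¹)
    starting complex + incoming ligand ⇌ leaving ligand + complex with one exchanged (K = 0.670, k = 2.10 × 10⁻⁴ M⁻¹ s⁻¹)
    protic impurity + incoming ligand → quenched reagent (k = 0.00190 M⁻¹ s⁻¹)
    complex with two exchanged + incoming ligand ⇌ leaving ligand + complex with three exchanged (K = 79.0, k = 6.30 × 10⁻⁵ M⁻¹ s⁻¹)

South's A is past its peak: at the end it is made 0.741 times as fast as it is used, each step taken net. Now cut the S charge to 0.21 M, all else as in south. ρ counts molar A, so the same reckoning gives 26.4% of this smaller charge. That flask gives 23.0%, which is 0.0483 M of A against 0.0493 M in south.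

The earlier runs and the new flask were generated by integration on assumed constants, and the scatter is random.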